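## Retrosynthetic overview

- Feature: the 11-membered carbocycle (C1 carrying the exocyclic CH2, C2=C3, C4 with two methyls, C5, C6 carrying the ester oxygen, C7, C8 with a methyl, =C9, C10, C11) has its C6 oxygen homoallylic to the E-trisubstituted C8=C9 alkene. This is the pattern of a terminal epoxide (C6, C7) and a hydride added across a methyl alkyne (C8≡C9).
- Disconnection 1: the C6–O acyl bond, back to the macrocyclic alcohol and TBS-protected vanillic acid.
- Disconnection 2 (key): ring bond C7–C8 by nickel-mediated reductive alkyne–epoxide coupling; the 11-membered ring is the only ring formed and is closed once the whole carbon chain is in place.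
- Disconnection 3: the open-chain dienyne epoxide from Wittig methylenation (C1=CH2), kinetic resolution of the epoxide (C6), and Horner–Wadsworth–Emmons olefination (C2=C3) of 2,2-dimethylpent-4-enal with a ketophosphonate made by dianion alkylation (C10–C11).

Key step: step 6

Remark: the single stereocentre C6 is (S) in the target. It comes from the (R)-epoxide, because opening at C7 changes the CIP ranking at C6 (C7 falls below C5), not the spatial arrangement.

## Route

Step 1
Reactants: 1 dimethyl (2-oxopropyl)phosphonate; 2 1-bromobut-2-yne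
Product: 4 dimethyl (2-oxohept-5-yn-1-yl)phosphonate, via phosphonate dianion 3 (not isolated)
Conditions: NaH, THF, 0 °C; n-BuLi, 0 °C; then 2, 0 °C to rt; 1 M HCl quench
Reagents that add atoms: none
Why: γ-Alkylation of a β-ketophosphonate dianion: the second deprotonation puts the more reactive carbanion on the terminal methyl, which displaces the primary propargylic bromide by SN2 while the phosphonate-stabilised carbon stays untouched.

Step 2
Reactants: 4 dimethyl (2-oxohept-5-yn-1-yl)phosphonate; 5 2,2-dimethylpent-4-enal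
Product: 7 (E)-4,4-dimethyldodeca-1,5-dien-10-yn-7-one, via sodium phosphonate 6 (not isolated)
Conditions: NaH, THF, 0 °C; then 5, 0 °C to rt
Reagents that add atoms: none
Why: Horner–Wadsworth–Emmons olefination of a non-enolisable aldehyde with a stabilised β-ketophosphonate anion, which should give the E-enone (C2=C3).

Step 3
Reactants: 7 (E)-4,4-dimethyldodeca-1,5-dien-10-yn-7-one
Product: 8 rac-(E)-2,2-dimethyl-1-(oxiran-2-yl)dec-3-en-8-yn-5-one
Conditions: mCPBA, NaHCO3, CH2Cl2, 0 °C to rt
Reagents that add atoms: mCPBA, O=C(OO)c1cccc(Cl)c1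
Why: Prilezhaev epoxidation: the electrophilic peracid should attack the isolated monosubstituted alkene faster than the electron-poor enone alkene (also shielded by quaternary C4) or the alkyne; C6 is formed as the racemate and resolved in step 4.

Step 4
Reactants: 8 rac-(E)-2,2-dimethyl-1-(oxiran-2-yl)dec-3-en-8-yn-5-one
Product: 9 (E)-2,2-dimethyl-1-[(2R)-oxiran-2-yl]dec-3-en-8-yn-5-one
Conditions: (R,R)-(salen)Co(OAc) (1 mol%; salen = N,N'-bis(3,5-di-tert-butylsalicylidene)cyclohexane-1,2-diamine dianion, acetate of trivalent cobalt), H2O (0.55 equiv), THF, 0 °C to rt; chromatography to remove the diol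
Reagents that add atoms: none
Why: Jacobsen hydrolytic kinetic resolution: the (R,R) catalyst hydrates the (S) enantiomer of a 2-alkyloxirane at its terminal carbon much faster, so the (R)-epoxide should remain in high enantiomeric purity and C6 is fixed here.

Step 5
Reactants: 9 (E)-2,2-dimethyl-1-[(2R)-oxiran-2-yl]dec-3-en-8-yn-5-one
Product: 10 (2R)-2-[(3E)-2,2-dimethyl-5-methylidenedec-3-en-8-yn-1-yl]oxirane
Conditions: Ph3PCH3Br, KOtBu, THF, 0 °C; then 9, 0 °C to rt
Reagents that add atoms: methyltriphenylphosphonium bromide, C[P+](c1ccccc1)(c1ccccc1)c1ccccc1.[Br-]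
Why: Wittig methylenation: the non-stabilised ylide adds 1,2 to the enone carbonyl (conjugate addition is blocked by quaternary C4 next to the β-carbon), and a terminal epoxide is inert to the ylide at this temperature.

Step 6
Reactants: 10 (2R)-2-[(3E)-2,2-dimethyl-5-methylidenedec-3-en-8-yn-1-yl]oxirane
Product: 12 (1S,3E,8E)-3,10,10-trimethyl-7-methylidenecycloundeca-3,8-dien-1-ol, via diethylborinate ester 11 (not isolated)
Conditions: Ni(cod)2 (20 mol%), PBu3 (40 mol%), BEt3 (3 equiv), toluene, 40 °C, syringe-pump addition of 10 over 20 h to a final 0.005 M; then aq. NaHCO3 work-up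
Reagents that add atoms: none
Why: Proposed new method: zerovalent nickel, with BEt3 acting as Lewis acid on the epoxide oxygen, is expected to open the epoxide by SN2-type oxidative addition at the unsubstituted carbon C7, the alkyne then inserts syn into the Ni–C7 bond so that C7 bonds to C8, and ethyl transfer from boron to nickel, β-hydride elimination of ethene and C–H reductive elimination put hydrogen on C9 cis to C7 and leave the C6 oxygen as diethylborinate 11, which is hydrolysed on work-up. The closest known reaction type is the nickel-catalysed, BEt3-promoted reductive coupling of alkynes with terminal epoxides, shown between two molecules and for five- and six-membered rings, together with nickel-catalysed alkyne–aldehyde reductive macrocyclisation; closing a medium ring this way is new. The 11-membered ring closes in endo mode for both partners (C6, C7, C8 and C9 all become ring atoms), helped by the gem-dimethyl group at C4 and the rigid E-diene, which bring the chain ends together. No stereocentre is created: C6 is not touched and keeps the configuration set in step 4, and the E geometry of C8=C9 follows from syn addition of C7 and H across the alkyne. The step needs the C7–C8 bond and not C7–C9 (which would give a 10-membered ring with an exocyclic ethylidene); the small methyl on C8 and the small phosphine PBu3 should direct carbon–carbon bond formation to C8, and because the two-carbon link from the alkyne ends at the inner diene carbon C1, a nickel-mediated diene–alkyne cycloaddition is geometrically excluded. Slow addition keeps 10 dilute so that coupling between two molecules is suppressed.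

Step 7
Reactants: 13 vanillic acid
Product: 15 4-[(tert-butyldimethylsilyl)oxy]-3-methoxybenzoic acid, via bis-silylated vanillate 14 (not isolated)
Conditions: TBSCl (2.5 equiv), imidazole, DMF, rt; then AcOH/THF/H2O, rt
Reagents that add atoms: tert-butyldimethylsilyl chloride, CC(C)(C)[Si](C)(C)Cl
Why: Silylation of both phenol and acid, then selective hydrolysis of the labile silyl ester under mild aqueous acid, to which the aryl silyl ether is stable.

Step 8
Reactants: 12 (1S,3E,8E)-3,10,10-trimethyl-7-methylidenecycloundeca-3,8-dien-1-ol; 15 4-[(tert-butyldimethylsilyl)oxy]-3-methoxybenzoic acid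
Product: 16 (1S,3E,8E)-3,10,10-trimethyl-7-methylidenecycloundeca-3,8-dien-1-yl 4-[(tert-butyldimethylsilyl)oxy]-3-methoxybenzoate
Conditions: EDC·HCl, DMAP, CH2Cl2, 0 °C to rt
Reagents that add atoms: none
Why: Steglich esterification: the carbodiimide activates the acid and DMAP transfers the acyl group to the secondary alcohol, so the C6–O bond is never broken and the (S) configuration is retained.

Step 9
Reactants: 16 (1S,3E,8E)-3,10,10-trimethyl-7-methylidenecycloundeca-3,8-dien-1-yl 4-[(tert-butyldimethylsilyl)oxy]-3-methoxybenzoate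
Product: 17 (1S,3E,8E)-3,10,10-trimethyl-7-methylidenecycloundeca-3,8-dien-1-yl 4-hydroxy-3-methoxybenzoate
Conditions: Bu4NF, AcOH (1:1), THF, 0 °C
Reagents that add atoms: none
Why: Fluoride cleavage of the aryl silyl ether, buffered with acetic acid so that the phenoxide does not attack the benzoate ester; the diene and the trisubstituted alkene are inert.

## Compound list

1 | dimethyl (2-oxopropyl)phosphonate | CC(=O)CP(=O)(OC)OC | starting material
2 | 1-bromobut-2-yne | CC#CCBr | starting material
3 | sodium lithium dianion of 1 | [Na+].[Li+].[CH2-]C(=O)[CH-]P(=O)(OC)OC | intermediate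
4 | dimethyl (2-oxohept-5-yn-1-yl)phosphonate | CC#CCCC(=O)CP(=O)(OC)OC | intermediate
5 | 2,2-dimethylpent-4-enal | C=CCC(C)(C)C=O | starting material
6 | sodium salt of 4 | [Na+].CC#CCCC(=O)[CH-]P(=O)(OC)OC | intermediate
7 | (E)-4,4-dimethyldodeca-1,5-dien-10-yn-7-one | C=CCC(C)(C)/C=C/C(=O)CCC#CC | intermediate
8 | rac-(E)-2,2-dimethyl-1-(oxiran-2-yl)dec-3-en-8-yn-5-one | CC#CCCC(=O)/C=C/C(C)(C)CC1CO1 | intermediate
9 | (E)-2,2-dimethyl-1-[(2R)-oxiran-2-yl]dec-3-en-8-yn-5-one | CC#CCCC(=O)/C=C/C(C)(C)C[C@@H]1CO1 | intermediate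
10 | (2R)-2-[(3E)-2,2-dimethyl-5-methylidenedec-3-en-8-yn-1-yl]oxirane | CC#CCCC(=C)/C=C/C(C)(C)C[C@@H]1CO1 | intermediate
11 | diethylborinate ester of 12 | C=C1/C=C/C(C)(C)C[C@@H](OB(CC)CC)C/C(C)=C/CC1 | intermediate
12 | (1S,3E,8E)-3,10,10-trimethyl-7-methylidenecycloundeca-3,8-dien-1-ol | C=C1/C=C/C(C)(C)C[C@@H](O)C/C(C)=C/CC1 | intermediate
13 | vanillic acid (4-hydroxy-3-methoxybenzoic acid) | COc1cc(C(=O)O)ccc1O | starting material
14 | tert-butyldimethylsilyl 4-[(tert-butyldimethylsilyl)oxy]-3-methoxybenzoate | COc1cc(C(=O)O[Si](C)(C)C(C)(C)C)ccc1O[Si](C)(C)C(C)(C)C | intermediate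
15 | 4-[(tert-butyldimethylsilyl)oxy]-3-methoxybenzoic acid | COc1cc(C(=O)O)ccc1O[Si](C)(C)C(C)(C)C | intermediate
16 | (1S,3E,8E)-3,10,10-trimethyl-7-methylidenecycloundeca-3,8-dien-1-yl 4-[(tert-butyldimethylsilyl)oxy]-3-methoxybenzoate | C=C1/C=C/C(C)(C)C[C@@H](OC(=O)c2ccc(O[Si](C)(C)C(C)(C)C)c(OC)c2)C/C(C)=C/CC1 | intermediate
17 | (1S,3E,8E)-3,10,10-trimethyl-7-methylidenecycloundeca-3,8-dien-1-yl 4-hydroxy-3-methoxybenzoate | C=C1/C=C/C(C)(C)C[C@@H](OC(=O)c2ccc(O)c(OC)c2)C/C(C)=C/CC1 | target

## Step count and risks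

Total: 9 steps. Longest linear sequence: 8 steps (steps 1 to 6, 8 and 9); step 7 is a one-step side branch.

**1. Step 6 (macrocyclisation).** What may go wrong: coupling between two molecules to oligomers, closure at C9 to the 10-membered ring, or binding of zerovalent nickel by the 1,3-diene so that turnover stops. The fallback makes the C7–C8(Me)=C9 unit between two molecules by known reactions and closes the ring at C2=C3 by an intramolecular Horner–Wadsworth–Emmons reaction. It sets out from aldehyde 5 (with phosphonate 1) and returns at alcohol 12.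

Aldehyde 5 is reduced (NaBH4, MeOH) to 2,2-dimethylpent-4-en-1-ol F1 and protected (NaH, 4-methoxybenzyl chloride, Bu4NI, DMF) as 1-{[(2,2-dimethylpent-4-en-1-yl)oxy]methyl}-4-methoxybenzene F2. mCPBA gives rac-2-{3-[(4-methoxyphenyl)methoxy]-2,2-dimethylpropyl}oxirane F3, and hydrolytic kinetic resolution as in step 4 leaves (2R)-2-{3-[(4-methoxyphenyl)methoxy]-2,2-dimethylpropyl}oxirane F4. LiC≡CH·H2NCH2CH2NH2 in DMSO opens F4 at the terminal carbon C7 to (4S)-7-[(4-methoxyphenyl)methoxy]-6,6-dimethylhept-1-yn-4-ol F5, which is silylated (TBSCl, imidazole, DMF) to tert-butyl{[(4S)-7-[(4-methoxyphenyl)methoxy]-6,6-dimethylhept-1-yn-4-yl]oxy}dimethylsilane F6.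

Negishi carboalumination (Me3Al, Cp2ZrCl2, CH2Cl2) adds methyl to C8 and aluminium to C9 in syn fashion. The alkenylalane is turned into its alanate with n-BuLi and trapped with paraformaldehyde, which should give (2E,5S)-5-[(tert-butyldimethylsilyl)oxy]-8-[(4-methoxyphenyl)methoxy]-3,7,7-trimethyloct-2-en-1-ol F7 with C10 in place. CBr4/PPh3 converts it into {[(4S,6E)-8-bromo-1-[(4-methoxyphenyl)methoxy]-2,2,6-trimethyloct-6-en-4-yl]oxy}(tert-butyl)dimethylsilane F8. Alkylation of dianion 3 (made from 1 as in step 1) with F8 forms C10–C11 and gives dimethyl [(5E,8S)-8-[(tert-butyldimethylsilyl)oxy]-11-[(4-methoxyphenyl)methoxy]-6,10,10-trimethyl-2-oxoundec-5-en-1-yl]phosphonate F9.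

DDQ (CH2Cl2, pH 7 buffer) removes the 4-methoxybenzyl group to give dimethyl [(5E,8S)-8-[(tert-butyldimethylsilyl)oxy]-11-hydroxy-6,10,10-trimethyl-2-oxoundec-5-en-1-yl]phosphonate F10, and Dess–Martin periodinane oxidises it to dimethyl [(5E,8S)-8-[(tert-butyldimethylsilyl)oxy]-6,10,10-trimethyl-2,11-dioxoundec-5-en-1-yl]phosphonate F11. Masamune–Roush conditions (LiCl, DIPEA, MeCN, high dilution) should close the ring to (2E,6S,8E)-6-[(tert-butyldimethylsilyl)oxy]-4,4,8-trimethylcycloundeca-2,8-dien-1-one F12. Wittig methylenation as in step 5 gives tert-butyldimethyl{[(1S,3E,8E)-3,10,10-trimethyl-7-methylidenecycloundeca-3,8-dien-1-yl]oxy}silane F13, and Bu4NF in THF releases 12.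

**2. Step 3 (epoxidation).** What may go wrong: Baeyer–Villiger oxidation of the ketone or oxidation of the alkyne competing with the slow epoxidation of a monosubstituted alkene. The fallback goes through the halohydrin instead of a peracid. It sets out from 7 and returns at 8: NBS in THF/H2O at 0 °C adds bromine and water across the terminal alkene in the Markovnikov sense to give rac-(E)-12-bromo-11-hydroxy-9,9-dimethyldodec-7-en-2-yn-6-one F14, and K2CO3 in MeOH at 0 °C closes it to the racemic epoxide 8.

**3. Step 5 (methylenation).** What may go wrong: enolisation of the ketone by the basic ylide, or attack of the ylide on the epoxide. The fallback is a Peterson olefination. It sets out from 9 and returns at 10: Me3SiCH2MgCl with CeCl3 in THF at −78 °C adds to the carbonyl to give (E)-2,2-dimethyl-1-[(2R)-oxiran-2-yl]-5-[(trimethylsilyl)methyl]dec-3-en-8-yn-5-ol F15 (both epimers at the carbinol, of no consequence), and KH in THF eliminates the silanolate to give diene 10.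

## Further compounds

F1 | step 6 | 2,2-dimethylpent-4-en-1-ol | C=CCC(C)(C)CO
F2 | step 6 | 1-{[(2,2-dimethylpent-4-en-1-yl)oxy]methyl}-4-methoxybenzene | C=CCC(C)(C)COCc1ccc(OC)cc1
F3 | step 6 | rac-2-{3-[(4-methoxyphenyl)methoxy]-2,2-dimethylpropyl}oxirane | COc1ccc(COCC(C)(C)CC2CO2)cc1
F4 | step 6 | (2R)-2-{3-[(4-methoxyphenyl)methoxy]-2,2-dimethylpropyl}oxirane | COc1ccc(COCC(C)(C)C[C@@H]2CO2)cc1
F5 | step 6 | (4S)-7-[(4-methoxyphenyl)methoxy]-6,6-dimethylhept-1-yn-4-ol | COc1ccc(COCC(C)(C)C[C@@H](O)CC#C)cc1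
F6 | step 6 | tert-butyl{[(4S)-7-[(4-methoxyphenyl)methoxy]-6,6-dimethylhept-1-yn-4-yl]oxy}dimethylsilane | COc1ccc(COCC(C)(C)C[C@@H](O[Si](C)(C)C(C)(C)C)CC#C)cc1
F7 | step 6 | (2E,5S)-5-[(tert-butyldimethylsilyl)oxy]-8-[(4-methoxyphenyl)methoxy]-3,7,7-trimethyloct-2-en-1-ol | COc1ccc(COCC(C)(C)C[C@@H](O[Si](C)(C)C(C)(C)C)C/C(C)=C/CO)cc1
F8 | step 6 | {[(4S,6E)-8-bromo-1-[(4-methoxyphenyl)methoxy]-2,2,6-trimethyloct-6-en-4-yl]oxy}(tert-butyl)dimethylsilane | COc1ccc(COCC(C)(C)C[C@@H](O[Si](C)(C)C(C)(C)C)C/C(C)=C/CBr)cc1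
F9 | step 6 | dimethyl [(5E,8S)-8-[(tert-butyldimethylsilyl)oxy]-11-[(4-methoxyphenyl)methoxy]-6,10,10-trimethyl-2-oxoundec-5-en-1-yl]phosphonate | COc1ccc(COCC(C)(C)C[C@@H](O[Si](C)(C)C(C)(C)C)C/C(C)=C/CCC(=O)CP(=O)(OC)OC)cc1
F10 | step 6 | dimethyl [(5E,8S)-8-[(tert-butyldimethylsilyl)oxy]-11-hydroxy-6,10,10-trimethyl-2-oxoundec-5-en-1-yl]phosphonate | OCC(C)(C)C[C@@H](O[Si](C)(C)C(C)(C)C)C/C(C)=C/CCC(=O)CP(=O)(OC)OC
F11 | step 6 | dimethyl [(5E,8S)-8-[(tert-butyldimethylsilyl)oxy]-6,10,10-trimethyl-2,11-dioxoundec-5-en-1-yl]phosphonate | O=CC(C)(C)C[C@@H](O[Si](C)(C)C(C)(C)C)C/C(C)=C/CCC(=O)CP(=O)(OC)OC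
F12 | step 6 | (2E,6S,8E)-6-[(tert-butyldimethylsilyl)oxy]-4,4,8-trimethylcycloundeca-2,8-dien-1-one | O=C1/C=C/C(C)(C)C[C@@H](O[Si](C)(C)C(C)(C)C)C/C(C)=C/CC1
F13 | step 6 | tert-butyldimethyl{[(1S,3E,8E)-3,10,10-trimethyl-7-methylidenecycloundeca-3,8-dien-1-yl]oxy}silane | C=C1/C=C/C(C)(C)C[C@@H](O[Si](C)(C)C(C)(C)C)C/C(C)=C/CC1
F14 | step 3 | rac-(E)-12-bromo-11-hydroxy-9,9-dimethyldodec-7-en-2-yn-6-one | CC#CCCC(=O)/C=C/C(C)(C)CC(O)CBr
F15 | step 5 | (E)-2,2-dimethyl-1-[(2R)-oxiran-2-yl]-5-[(trimethylsilyl)methyl]dec-3-en-8-yn-5-ol | CC#CCCC(O)(C[Si](C)(C)C)/C=C/C(C)(C)C[C@@H]1CO1
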